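Count in millimoles per litre, not in percent.

| flask | Zb | Za | temperature | remark | time |
|---|---|---|---|---|---|
| red | 14 mM | 2.1 µM | 24 °C | run made earlier |  |
| violet | 32 mM | 2.1 µM | 32 °C | run made earlier |  |
| amber | 21 mM | 3.2 µM | 24 °C | run made earlier |  |
| dusk | 21 mM | 2.1 µM | 35 °C |  | 50 min |
| dawn | 21 mM | 2.1 µM | 20 °C |  | 50 min |

| run | time / min | Zd / % | Zb / % |
|---|---|---|---|
| red | 6.00 | 9.3 | 92.8 |
| red | 15.0 | 17.1 | 81.4 |
| red | 25.0 | 29.1 | 69.9 |
| red | 40.0 | 46.1 | 53.5 |
| red | 80.0 | 84.3 | 15.2 |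
| violet | 4.00 | 2.4 | 97.9 |
| violet | 12.0 | 5.5 | 94.1 |
| violet | 25.0 | 13.4 | 86.8 |
| violet | 40.0 | 21.1 | 80.0 |
| violet | 50.0 | 22.8 | 75.1 |
| amber | 6.00 | 6.3 | 92.5 |
| amber | 15.0 | 13.6 | 85.7 |
| amber | 25.0 | 24.8 | 75.3 |
| amber | 40.0 | 38.9 | 62.3 |
| amber | 80.0 | 76.9 | 23.9 |

(scatter of a reading: 1 percentage point)

- what was read earlier has a scatter of 1 percentage point, one standard deviation

* which flask leads in amount of Zd, in percent of the Zb charged ("all alike" within 1.5 percentage points) (dusk / dawn / all alike)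
* how much Zd is there at the end, in percent of the Zb charged: dusk
* how much Zd is there at the end, in percent of the Zb charged: dawn

*What do you read from the runs?* Zd made per litre and minute, up to 40.0 min. Red gives 0.161 mM min⁻¹ and violet 0.169 mM min⁻¹, although Zb and temperature both differ. Their mean is 0.165 mM min⁻¹; I call it r, the rate of Zd formation at 2.1 µM Za as read from these two runs, taken as zero order in Zb.

*Your answer, then?* My own reckoning is r·t divided by the charge, which gives 39.3 % in both dusk and dawn, so I say all alike.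

*Put that back in: does r still hold at the end?* That answer leaves 12.7 mM Zb. This is more than the 7.49 mM in red at 40.0 min, and red's mean rate was 0.163 mM min⁻¹ up to 25.0 min and 0.161 mM min⁻¹ up to 40.0 min. The answer stands.

*Could Zb and temperature cancel between red and violet?* They could, and this is my weak spot. Amber, with 3.2 µM Za and 21 mM Zb, runs at 0.204 mM min⁻¹, which is 1.27 times red for 1.52 times the Za. That may mean Zb above 14 mM slows the flask, or that Za counts less than in proportion. I keep r.

The forecast differs from my reckoning. It has dusk leading, with dusk at 52 % (range 38 % to 65 %) and dawn at 25 % (range 20 % to 30 %), holding that “the temperature factor is about 1.6 per 8 °C”.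

The flasks give all alike: dusk 39.2 %, dawn 38.1 %. At 50.0 min, dusk holds 37.9 % of its catalyst as Zc, a form outside the working round, and dawn 0.266 %. In the unit of r, the mean rates of Zd formation up to 50 min are 0.165 mM min⁻¹ for dusk and 0.160 mM min⁻¹ for dawn, against r of 0.165 mM min⁻¹.

    Za → Zc (k = 1.70 × 10⁻⁵ s⁻¹, Ea = 260 kJ mol⁻¹)
    Zb + Za → Zd + Za, rate k2*[Zb]*[Za]/(1 + ([Zb]/Km2) + ([Zb]/Ksi2)^2) (2.80 mM, 15.0 mM, k = 12000 L mol⁻¹ s⁻¹, Ea = 13.0 kJ mol⁻¹)
    2 Za ⇌ Ze, settled at all times (K = 8.30 × 10⁷ L mol⁻¹, ΔH = 12.0 kJ mol⁻¹)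
    (constants at 20 °C)

Now take dawn's flask charged with 8.4 mM Zb. The first round with r gives 98.2 % Zd, leaving 0.146 mM Zb, which is below the 2.13 mM Zb read in red at 80.0 min. The second round therefore uses the rate read in red between 40.0 min and 80.0 min, 0.134 mM min⁻¹, and gives 79.8 % Zd; that flask gives 77.2 %.

The runs are calculated on assumed constants.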